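The data stem from a simulated flask for an exercise.

The north-east flask is leaner than the north-west run, yet both charge reagent and substrate in the ratio 1.50, and that shared ratio lets one progress curve be read for the other.

| flask | substrate | reagent | target | time |
|---|---|---|---|---|
| north-west | 50.0 mM | 75.0 mM |  |  |
| east | 50.0 mM | 75.0 mM | 15.0 mM |  |
| west | 150 mM | 75.0 mM |  |  |
| north-east | 20.0 mM | 30.0 mM |  | 9.1 min |

- north-west run (time / min: [target] / mM): 1.1: 14.92; 2.3: 22.94; 3.4: 27.64; 4.5: 30.30; 5.7: 32.45; 6.8: 33.59; 8.0: 34.56; 9.1: 35.33
- east run (time / min: [target] / mM): 1.1: 29.60; 2.3: 37.46; 3.4: 41.61; 4.5: 44.34; 5.7: 45.99; 6.8: 47.50; 8.0: 48.22; 9.1: 48.70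
- west run (time / min: [target] / mM): 1.1: 34.47; 2.3: 47.70; 3.4: 53.79; 4.5: 57.42; 5.7: 59.77; 6.8: 61.50; 8.0: 62.49; 9.1: 63.35

(readings scatter by 0.2 mM)

- Overall: substrate + reagent -> target.
- Constant volume, constant temperature.
- "The second partner" is reagent.
- An order is taken over about fifteen percent of the charge, up and down.

* reaction order in [substrate] at the outset, round the charge of the north-west run, defined at two percent of the substrate turned into target (one fixed amount of target, the same in the runs compared)
* target in the north-east run at 9.1 min, as a share of the substrate charged

Mass-action constants from the first readings of the north-west and west runs give an order in [substrate] of 0.895, a reading I take as one; reagent is charged at 75.0 mM in the north-west, east and west runs, so its order of one is assumed.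

If each step joins two molecules, rates scale with the square of a common dilution and amounts with its first power, so curves at one ratio of charges coincide when target, as a share of substrate, is plotted against charged [substrate] times time. The number to carry is therefore the reduced time, 0.400, the charged [substrate] times time of the north-east flask over that of the last north-west reading. At 9.1 min the north-east flask thus stands where the north-west run stood at 3.64 min, and interpolation between the readings at 3.4 min and 4.5 min gives 56.4%.

A first-order back reaction lies outside this scaling, and the flattening ends of the curves invite one. Read as a balance, the last north-west reading makes the 15.0 mM of target added in the east run cost about 2.74 mM by 2.3 min, yet the east run has made just 0.480 mM less, so the reduced time is kept.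

The forecast, holding that “The plateaus fit a reversible reaction”, gave an order of 0.8 and 48%, against my one and 56.4%. The flask gives 1.0 and 56.6%.

    substrate + reagent → target + by-product (5.166 /M/min)
    2 substrate → homo dimer (1.170 /M/min)
    target + reagent → side product (0.2712 /M/min)

Each step of this scheme takes two molecules, the condition under which the reduced time 0.400 was reckoned. Substrate lost to homo dimer costs the north-east flask target: at 9.1 min that flask stands at 56.6% with the step and 62.1% without it, a difference of 5.5 percentage points.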